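Count the substrate by what is missing, not by what is made. The question concerns Tuesday's flask, followed so far to 80.0 min.

| flask | substrate | partner | remark | time |
|---|---|---|---|---|
| Tuesday's | 0.10 M | 0.105 M | the very flask that is asked about, followed so far |  |
| Sunday's | 0.20 M | 0.105 M | run made earlier |  |
| flask | 0.10 M | 0.105 M |  | 6.0 h |

Tuesday's run (percent of the substrate charged)

| time / min | substrate / % | mono adduct / % |
|---|---|---|
| 12.0 | 7.1 | 87.4 |
| 25.0 | 2.8 | 90.4 |
| 40.0 | 1.6 | 91.6 |
| 50.0 | 0.9 | 91.4 |
| 60.0 | 0.4 | 91.5 |
| 80.0 | 0.3 | 91.9 |

Sunday's run (percent of the substrate charged)

| time / h | substrate / % | mono adduct / % |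
|---|---|---|
| 0.667 | 22.1 | 52.0 |
| 1.33 | 14.1 | 51.6 |
| 2.00 | 11.3 | 52.3 |
| 3.00 | 8.0 | 52.0 |
| 4.00 | 6.2 | 52.4 |

(standard deviation of a reading: 0.3 percentage points)

- the earlier runs were read with a standard deviation of 0.3 percentage points

* how much substrate there is at 6.0 h, in percent of the substrate charged
* how much mono adduct there is at 6.0 h, in percent of the substrate charged
* how much double product there is at 6.0 h, in percent of the substrate charged

Tuesday's flask looks contradictory. Its partner stands at 1.05 equivalents, so the charge allows mono adduct from all the substrate, yet at 80.0 min the readings are 91.9% mono adduct and 0.3% substrate. Call the gap the share of the substrate charged that is neither substrate nor mono adduct; at that reading it is 7.80%.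

Sunday's run clears this up. Its mono adduct reads between 51.6% and 52.4%, against the 52.5% its partner charge allows, while substrate falls from 22.1% to 6.2%. Its gap therefore grows from 25.9% to 41.4%, so substrate leaves without a net gain of mono adduct.

In Tuesday's flask the gap reads 8.10% at 60.0 min, then 7.80%, a step the size of the scatter. My reckoning for 6.0 h is therefore substrate near zero and mono adduct 92.2%. Double product is not read, so I take the gap, itself a reading with scatter, as my estimate of the most it holds.

The forecast gives 0% substrate, 91.8% mono adduct and 8.2% double product, on this ground: “Double product therefore needs no further partner, and the mono adduct is not consumed.” My mono adduct stands 0.4 points above its figure.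

The flask gives 0% substrate, 92.4% mono adduct and 4.45% double product; all three forecast values count as right within the tolerance, though double product lies below the 7.5% low end of the forecast's range.

    substrate + partner → mono adduct + released group (k = 0.120 M⁻¹ s⁻¹)
    partner + mono adduct ⇌ double product + released group (K = 1.30, k = 0.00200 M⁻¹ s⁻¹)
    2 substrate → homo dimer (k = 0.00240 M⁻¹ s⁻¹)

The gap in this flask is 7.60%: double product plus 3.20% homo dimer, each homo dimer counted as two. At the start substrate goes to mono adduct 26 times as fast as to homo dimer, and its half-life by that step, 0.92 min, is shorter than the 0.92 h of mono adduct by the forward step to double product alone, both with the other concentrations as charged. The forecast's ground fails in the neighbour with 0.040 M substrate and 2.62 equiv of partner: substrate is 0%, mono adduct 49.9%, and the gap, 50.1%, holds 49.3% double product.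

The numbers in the tables were generated by integration with constants of no real substance, and the scatter is random.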